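A pitfall at this bench: a short lag and a long steady slope are two times in series, and the readings do not say which step owns which.

all flasks: solid substrate 0.10 M; free catalyst 15 mM
- teal: second substrate 0.20 M; reagent 0.30 M; protic impurity 0.050 M; the very flask that is asked about, followed so far
- ochre: second substrate 0.20 M; reagent 0.30 M; protic impurity 0.034 M; run made earlier
- flask: second substrate 0.200 M; reagent 0.300 M; protic impurity 0.0500 M

| run | time / h | target / % |
|---|---|---|
| teal | 1.33 | 1.5 |
| teal | 4.00 | 7.8 |
| teal | 6.00 | 12.9 |
| teal | 10.0 | 22.0 |
| teal | 15.0 | 33.6 |
| teal | 20.0 | 41.8 |
| ochre | 1.50 | 1.8 |
| ochre | 5.00 | 9.6 |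
| ochre | 8.00 | 17.9 |
| ochre | 12.0 | 26.6 |
| ochre | 20.0 | 40.6 |
| ochre | 25.0 | 47.1 |

(each reading ± 0.5 percentage points)

1. apparent order in free catalyst when 50% of the solid substrate are converted (what has only dissolved counts as not reacted) (percent change of the rate of making target for one percent more free catalyst charged)

- given per volume of solution although it is solid: solid substrate
- at the start none of the solid substrate is in solution
- what has only dissolved of solid substrate counts as not reacted
- no earlier run changes the charge of free catalyst; that part of a forecast is a guess

The teal flask holds 41.8% target at 20.0 h. Between 4.00 h and 10.0 h it gains 0.0237 /h of its charge. So a molecule of solid substrate waits about 42.3 h, and the straight line starts after a lag of 0.704 h.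

My bet, which no run tests: the lag is dissolving, and the long wait is the reaction, the rate-limiting step. More free catalyst should then shrink the reaction time and leave the lag as it is, so I take the order to equal the chemical share, the wait over wait plus lag: 0.984. The lag is far shorter than the wait.

Expect half conversion near 21.8 h. Weigh the free catalyst charge with care: the rate should follow it almost in proportion.

The forecast gives 0.3, holding that “dissolution looks largely rate-limiting”, and I part from it there.

    starting material + free catalyst ⇌ catalyst intermediate A (K = 10.0 /M, k = 0.560 /M/min)
    reagent + catalyst intermediate A → free catalyst + target (k = 0.0500 /M/min)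
    second substrate + free catalyst ⇌ catalyst intermediate B (K = 57.0 /M, k = 0.240 /M/min)
    reagent + catalyst intermediate B → free catalyst + second product (k = 0.130 /M/min)
    second substrate + protic impurity → quenched substrate (k = 0.0200 /M/min)
    solid substrate ⇌ starting material, rate k6*(cs6 - [starting material]) while solid is left; crystals form when [starting material] > cs6 (solubility = 0.0750 M, k = 0.0150 /min)

The teal flask gives 0.93, a little below my share. Solid substrate is down to 11.5% at 0.250 d, with target at 13.0%. Half conversion comes at 0.947 d, later than my 0.910 d. The ochre run, read between 5.00 h and 12.0 h, gains 0.0243 /h after a lag of 1.05 h, so its chemical share is 0.975.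

The earlier runs and the new flask are calculated for an exercise, and the scatter is random.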